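**Retrosynthetic overview**

1. Locants: C1 ketone carbon, C2 ring carbon bearing the CH2O carbon C7, C3 alkene CH, C4 carbinol carbon of the ring tiglate, C5 isopropyl-bearing carbon, C6 acetate carbon. Target 18 ⇐ alcohol 16 + tiglic acid 17 (C4–O, Mitsunobu with inversion) ⇐ isopropenyl compound 15 (hydrogenation).
2. The only ring, the cyclohexenone ring of 15, is opened at C1–C2 and C4–C5 into stannyl enal 6 and acid chloride 13. Forward, in one flask: acyl–alkenyl Stille coupling (C1–C2), then carbonyl-ene cyclization (C4–C5), which closes the ring.
3. Enabling feature: on the cyclohexenone ring the carbinol C4 lies between the alkene carbon C3 and C5 with its isopropyl group, and the C1 ketone is conjugated with C2=C3. At the isopropenyl level, C4(OH)–C5–C(CH3)=CH2 is the homoallylic-alcohol retron of a carbonyl-ene reaction of a (Z)-enal onto a 2-methylprop-1-enyl group (as in neral to isopiperitenol), and C1–C2 is an acyl–alkenyl bond open to cross-coupling.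
4. 6 ⇐ 3,3-diethoxyprop-1-yne 1 (hydroxymethylation, hydroxyl-directed trans-hydrostannation, tigloylation of C7–OH, acetal hydrolysis). 13 ⇐ diethyl oxalate 7 + Grignard reagent 8 (keto acid, enzymatic reduction, acetylation, acid chloride).
5. Stereochemistry: C6 is set by the enzyme; C5 and C4 are relayed from C6 in the ene event; C4 is inverted when the second tiglate is installed. The acetate and the C7 tiglate are carried in from the fragments, so no protecting group is used on the ring.

Key step: step 9

Remark: The 2-hydroxyisocaproate dehydrogenase is assumed to accept 10, the 3,4-unsaturated analogue of its natural substrate 4-methyl-2-oxopentanoate; "tigloyl" means (E)-2-methylbut-2-enoyl throughout.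

**Route**

Step 1
Reactants: 1 3,3-diethoxyprop-1-yne
Product: 2 4,4-diethoxybut-2-yn-1-ol
Conditions: n-BuLi, THF, −78 °C; (CH2O)n, −78 °C to rt; H2O
Reagents that add atoms: paraformaldehyde (as formaldehyde), C=O
Why: Deprotonation of the terminal alkyne and 1,2-addition of the lithium acetylide to formaldehyde is a standard hydroxymethylation, and the acetal is inert to the base.

Step 2
Reactants: 2 4,4-diethoxybut-2-yn-1-ol
Product: 3 (Z)-4,4-diethoxy-2-(tributylstannyl)but-2-en-1-ol
Conditions: Bu3SnH, [Cp*RuCl]4 (cat.), CH2Cl2, rt
Reagents that add atoms: tributyltin hydride, CCCC[SnH](CCCC)CCCC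
Why: Ruthenium-catalysed trans-hydrostannation of a propargylic alcohol places tin on the alkyne carbon next to the free hydroxyl (hydrogen bond from OH to the chloride ligand) and hydrogen anti to it, so tin ends cis to the acetal carbon, the geometry the ring closure needs.

Step 3
Reactants: 3 (Z)-4,4-diethoxy-2-(tributylstannyl)but-2-en-1-ol; 4 tigloyl chloride
Product: 5 (Z)-4,4-diethoxy-2-(tributylstannyl)but-2-en-1-yl tiglate
Conditions: pyridine, DMAP (cat.), CH2Cl2, 0 °C
Reagents that add atoms: none
Why: DMAP-catalysed acylation of the primary allylic alcohol installs the C7 tiglate of the target early, with pyridine as a base too weak to deconjugate the acyl chloride.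

Step 4
Reactants: 5 (Z)-4,4-diethoxy-2-(tributylstannyl)but-2-en-1-yl tiglate
Product: 6 (Z)-4-oxo-2-(tributylstannyl)but-2-en-1-yl tiglate
Conditions: LiBF4, MeCN/H2O (98:2), rt
Reagents that add atoms: water, O
Why: Mild acetal hydrolysis of the allylic diethyl acetal unmasks the enal without protodestannylation, and the (Z) geometry is held by the contact between the formyl oxygen and tin.

Step 5
Reactants: 7 diethyl oxalate; 8 2-methylprop-1-enylmagnesium bromide
Product: 10 4-methyl-2-oxopent-3-enoic acid, via ethyl 4-methyl-2-oxopent-3-enoate 9 (not isolated)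
Conditions: THF, −78 °C (Grignard reagent added to excess oxalate); then LiOH, H2O, 0 °C; then HCl (aq) to pH 2
Reagents that add atoms: lithium hydroxide, [Li+].[OH-]
Why: Mono-addition of the Grignard reagent to the oxalate diester at low temperature (the tetrahedral magnesium hemiketal resists a second addition) gives the alpha-keto ester 9, whose activated ester is saponified in the same flask (Grignard acylation followed by ester hydrolysis).

Step 6
Reactants: 10 4-methyl-2-oxopent-3-enoic acid
Product: 11 (R)-2-hydroxy-4-methylpent-3-enoic acid
Conditions: a 2-hydroxyisocaproate dehydrogenase (chosen by screening for the (R)-hydroxy acid), formate dehydrogenase, NAD+ (cat.), HCO2NH4, phosphate buffer pH 7, 30 °C; then HCl (aq)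
Reagents that add atoms: none
Why: NADH-dependent enzymatic carbonyl reduction with formate-driven cofactor recycling: the chosen dehydrogenase delivers hydride to one face of the 2-oxo acid and sets C6 as (R), the alkene lying outside its reactivity.

Step 7
Reactants: 11 (R)-2-hydroxy-4-methylpent-3-enoic acid
Product: 12 (R)-2-acetoxy-4-methylpent-3-enoic acid
Conditions: Ac2O, pyridine, CH2Cl2, 0 °C to rt; aqueous work-up
Reagents that add atoms: acetic anhydride, CC(=O)OC(C)=O
Why: O-Acetylation of the alpha-hydroxy acid (any mixed anhydride is hydrolysed on aqueous work-up) installs the C6 acetate of the target without touching the stereocenter.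

Step 8
Reactants: 12 (R)-2-acetoxy-4-methylpent-3-enoic acid
Product: 13 (R)-2-acetoxy-4-methylpent-3-enoyl chloride
Conditions: 1-chloro-N,N,2-trimethylprop-1-en-1-amine, CH2Cl2, 0 °C to rt; used crude
Reagents that add atoms: 1-chloro-N,N,2-trimethylprop-1-en-1-amine, CC(C)=C(Cl)N(C)C
Why: The alpha-chloroenamine converts the acid into its chloride under neutral conditions, so that neither HCl (ionisation of the allylic acetate) nor base (ketene formation and loss of the C6 configuration) is present.

Step 9
Reactants: 6 (Z)-4-oxo-2-(tributylstannyl)but-2-en-1-yl tiglate; 13 (R)-2-acetoxy-4-methylpent-3-enoyl chloride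
Product: 15 (4R,5S,6R)-6-acetoxy-4-hydroxy-5-(prop-1-en-2-yl)-2-(tigloyloxymethyl)cyclohex-2-en-1-one, via (Z)-4-oxo-2-enal 14 (not isolated)
Conditions: Pd2(dba)3 (2.5 mol %), P(2-furyl)3 (10 mol %), CuI (10 mol %), CO (1 atm), toluene, 40 °C; then argon purge, Me2AlCl (2.5 equiv), −78 to −30 °C; aqueous potassium sodium tartrate
Reagents that add atoms: none
Why: Oxidative addition of zerovalent palladium into the C–Cl bond of 13, tin-to-palladium transfer of the alkenyl group of 6 (helped by CuI and by the contact between the cis-formyl oxygen and tin) and reductive elimination with retention of alkene geometry form C1–C2 and give the (Z)-4-oxo-2-enal 14; this is an acid chloride/alkenylstannane Stille coupling, and the CO atmosphere suppresses decarbonylation of the acyl palladium species. Me2AlCl then binds the formyl oxygen and the 2-methylprop-1-enyl group attacks C4 through C5 while an allylic methyl hydrogen shifts to oxygen, a concerted type 1 carbonyl-ene reaction whose closest models are the cyclizations of neral to isopiperitenol and of citronellal to isopulegol. The cyclohexenone ring, the only ring, is closed by this ene reaction in the 6-exo mode with respect to the formyl C=O, through a half-chair transition state with the aldehyde s-trans to C2=C3. C5 is controlled by A(1,3) strain: the (Z)-methyl of the isopropylidene group forces C6–H into the alkene plane, so C4 adds to the alkene face anti to the acetate and the isopropenyl group ends trans to OAc (5S from 6R); C4 is controlled by the s-trans enal and the closed, trans-fused ene transition state, which place the aluminium-bound oxygen pseudo-equatorial and trans to the isopropenyl group (4R). The step needs coupling at the acid chloride in the presence of the formyl group and both esters (neutral palladium conditions), retention of the (Z) geometry that puts C1 and C4 on the same side (stereospecific coupling), and attack at the formyl carbon rather than at the enone (the alternatives are a 5-endo closure onto C3 or an anti-Bredt hetero-Diels–Alder adduct). Me2AlCl also removes the proton of the new hydroxyl as methane, so the allylic acetate and the C6 stereocenter are not exposed to protic acid.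

Step 10
Reactants: 15 (4R,5S,6R)-6-acetoxy-4-hydroxy-5-(prop-1-en-2-yl)-2-(tigloyloxymethyl)cyclohex-2-en-1-one
Product: 16 (4R,5S,6R)-6-acetoxy-4-hydroxy-5-isopropyl-2-(tigloyloxymethyl)cyclohex-2-en-1-one
Conditions: H2 (1 atm), RhCl(PPh3)3 (5 mol %), benzene, rt
Reagents that add atoms: none
Why: Homogeneous hydrogenation with RhCl(PPh3)3 reduces the unhindered 1,1-disubstituted isopropenyl alkene far faster than the trisubstituted, conjugated alkenes of the enone and of the tiglate, the selectivity known from carvone to carvotanacetone; no stereocenter is created.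

Step 11
Reactants: 16 (4R,5S,6R)-6-acetoxy-4-hydroxy-5-isopropyl-2-(tigloyloxymethyl)cyclohex-2-en-1-one; 17 tiglic acid
Product: 18 (4S,5S,6R)-6-acetoxy-5-isopropyl-4-(tigloyloxy)-2-(tigloyloxymethyl)cyclohex-2-en-1-one (target)
Conditions: PPh3, DIAD, toluene, 0 °C to rt
Reagents that add atoms: none
Why: Mitsunobu esterification: the equatorial allylic C4 hydroxyl is activated as its oxyphosphonium ion and displaced by tiglate in an SN2 reaction with inversion (4R to 4S), which gives the 4,5-cis relationship of the target, while an anti-periplanar E2 pathway is not available to an equatorial leaving group.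

**Compound list**

1 | 3,3-diethoxyprop-1-yne | C#CC(OCC)OCC | starting material
2 | 4,4-diethoxybut-2-yn-1-ol | OCC#CC(OCC)OCC | intermediate
3 | (Z)-4,4-diethoxy-2-(tributylstannyl)but-2-en-1-ol | OC/C(=C/C(OCC)OCC)[Sn](CCCC)(CCCC)CCCC | intermediate
4 | (E)-2-methylbut-2-enoyl chloride (tigloyl chloride) | C/C=C(\C)C(=O)Cl | starting material
5 | (Z)-4,4-diethoxy-2-(tributylstannyl)but-2-en-1-yl (E)-2-methylbut-2-enoate | C/C=C(\C)C(=O)OC/C(=C/C(OCC)OCC)[Sn](CCCC)(CCCC)CCCC | intermediate
6 | (Z)-4-oxo-2-(tributylstannyl)but-2-en-1-yl (E)-2-methylbut-2-enoate | C/C=C(\C)C(=O)OC/C(=C/C=O)[Sn](CCCC)(CCCC)CCCC | intermediate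
7 | diethyl oxalate | CCOC(=O)C(=O)OCC | starting material
8 | 2-methylprop-1-enylmagnesium bromide | CC(C)=C[Mg]Br | starting material
9 | ethyl 4-methyl-2-oxopent-3-enoate | CCOC(=O)C(=O)C=C(C)C | intermediate
10 | 4-methyl-2-oxopent-3-enoic acid | CC(C)=CC(=O)C(=O)O | intermediate
11 | (R)-2-hydroxy-4-methylpent-3-enoic acid | CC(C)=C[C@@H](O)C(=O)O | intermediate
12 | (R)-2-acetoxy-4-methylpent-3-enoic acid | CC(C)=C[C@@H](OC(C)=O)C(=O)O | intermediate
13 | (R)-2-acetoxy-4-methylpent-3-enoyl chloride | CC(C)=C[C@@H](OC(C)=O)C(=O)Cl | intermediate
14 | (Z)-2-[(R)-2-acetoxy-4-methylpent-3-enoyl]-4-oxobut-2-en-1-yl (E)-2-methylbut-2-enoate | C/C=C(\C)C(=O)OC/C(=C/C=O)C(=O)[C@H](OC(C)=O)C=C(C)C | intermediate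
15 | (4R,5S,6R)-6-acetoxy-4-hydroxy-5-(prop-1-en-2-yl)-2-{[(E)-2-methylbut-2-enoyloxy]methyl}cyclohex-2-en-1-one | C/C=C(\C)C(=O)OCC1=C[C@@H](O)[C@H](C(C)=C)[C@@H](OC(C)=O)C1=O | intermediate
16 | (4R,5S,6R)-6-acetoxy-4-hydroxy-5-isopropyl-2-{[(E)-2-methylbut-2-enoyloxy]methyl}cyclohex-2-en-1-one | C/C=C(\C)C(=O)OCC1=C[C@@H](O)[C@H](C(C)C)[C@@H](OC(C)=O)C1=O | intermediate
17 | (E)-2-methylbut-2-enoic acid (tiglic acid) | C/C=C(\C)C(=O)O | starting material
18 | (4S,5S,6R)-6-acetoxy-5-isopropyl-4-[(E)-2-methylbut-2-enoyloxy]-2-{[(E)-2-methylbut-2-enoyloxy]methyl}cyclohex-2-en-1-one | C/C=C(\C)C(=O)OCC1=C[C@H](OC(=O)/C(C)=C/C)[C@H](C(C)C)[C@@H](OC(C)=O)C1=O | target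

**Step count and risks**

Total steps: 11. Longest linear sequence: 7 steps (5, 6, 7, 8, 9, 10, 11; the branch 1, 2, 3, 4, 9, 10, 11 is equally long).

The three steps most likely to fail:

1. Step 9 (key step). Possible failures are slow transfer of the fully substituted alkenyl group from tin to palladium, an uncontrolled thermal ene reaction of the free oxo-enal during the coupling, or consumption of Me2AlCl by phosphine and metal residues, which would lower the facial control at C4 and C5. The fallback separates the two bond formations and keeps the aldehyde masked during the coupling. It sets out from acetal 5 and acid chloride 13: the same palladium/copper Stille coupling should give the keto acetal (Z)-2-[(R)-2-acetoxy-4-methylpent-3-enoyl]-4,4-diethoxybut-2-en-1-yl tiglate F1, which can be purified. LiBF4 in wet MeCN then unmasks it to oxo-enal 14, isolated in this variant. A separate ene cyclization of pure 14 with Me2AlCl at −78 °C comes back to the route at 15.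

2. Step 11. The oxyphosphonium ion at the hindered C4, flanked by the isopropyl-bearing C5, may not be displaced by the weakly acidic tiglic acid, or may eliminate toward a cyclohexadienone that aromatizes. The fallback sets out from 16 and splits inversion from tigloylation. Mitsunobu reaction with the stronger and smaller chloroacetic acid (PPh3, DIAD, toluene) should give the inverted ester (4S,5S,6R)-6-acetoxy-4-(chloroacetoxy)-5-isopropyl-2-(tigloyloxymethyl)cyclohex-2-en-1-one F2. Thiourea with NaHCO3 in ethanol removes the chloroacetyl group in the presence of the acetate and the tiglate to give the 4,5-cis alcohol (4S,5S,6R)-6-acetoxy-4-hydroxy-5-isopropyl-2-(tigloyloxymethyl)cyclohex-2-en-1-one F3. Acylation with tigloyl chloride 4 (pyridine, DMAP) then returns to the route at 18 with retention. The same last operation would also carry through any 4,5-cis alcohol that step 9 might deliver, because after step 10 that compound is F3.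

3. Step 8. The C6 configuration may erode through ketene formation, or the allylic acetate may ionise, while the acid chloride is made and handled. The fallback avoids the acid chloride and sets out from acid 12. Carbodiimide esterification with ethanethiol (DCC, DMAP cat., CH2Cl2, 0 °C) should give S-ethyl (R)-2-acetoxy-4-methylpent-3-enethioate F4. Liebeskind–Srogl coupling of F4 with stannane 6 (Pd2(dba)3, P(2-furyl)3, copper diphenylphosphinate CuO2PPh2, THF, rt, base-free) gives oxo-enal 14 in the flask, and Me2AlCl as in step 9 returns to the route at 15.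

**Further compounds**

F1 | step 9 | (Z)-2-[(R)-2-acetoxy-4-methylpent-3-enoyl]-4,4-diethoxybut-2-en-1-yl (E)-2-methylbut-2-enoate | C/C=C(\C)C(=O)OC/C(=C/C(OCC)OCC)C(=O)[C@H](OC(C)=O)C=C(C)C
F2 | step 11 | (4S,5S,6R)-6-acetoxy-4-(2-chloroacetoxy)-5-isopropyl-2-{[(E)-2-methylbut-2-enoyloxy]methyl}cyclohex-2-en-1-one | C/C=C(\C)C(=O)OCC1=C[C@H](OC(=O)CCl)[C@H](C(C)C)[C@@H](OC(C)=O)C1=O
F3 | step 11 | (4S,5S,6R)-6-acetoxy-4-hydroxy-5-isopropyl-2-{[(E)-2-methylbut-2-enoyloxy]methyl}cyclohex-2-en-1-one | C/C=C(\C)C(=O)OCC1=C[C@H](O)[C@H](C(C)C)[C@@H](OC(C)=O)C1=O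
F4 | step 8 | S-ethyl (R)-2-acetoxy-4-methylpent-3-enethioate | CCSC(=O)[C@H](OC(C)=O)C=C(C)C
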